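## Structural features

The target is a 6H-isochromene-6,8(7H)-dione (azaphilone). A pyran ring (O2, C1, C8a, C4a, C4, C3) is fused through C4a–C8a to a cyclohexenedione ring (C5, C6, C7, C8). The two rings share one cross-conjugated chromophore, O2–C1=C8a–C8=O and C3=C4–C4a=C5–C6=O. C3 carries an (E)-2-carboxyvinyl chain (C9=C10–C11O2H).

C7 is the only stereocentre. It is quaternary, bears a methyl group and the ester oxygen of a 2,4-dihydroxy-6-methylbenzoate, and lies between the C6 and C8 carbonyl groups. It has no stereogenic neighbour, so only absolute control is needed.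

C7 is stereogenic only because its two acyl flanks differ (C6–C5H against C8–C8a=C1). In a 2,2-disubstituted 5-alkylcyclohex-4-ene-1,3-dione that lacks the C1 carbon, the flanks exchange by enolisation and the centre racemises.

The fragile parts are:
- C1 of the pyran, which takes up amines and other nucleophiles;
- the tertiary ester, hindered on both the acid and the alcohol side;
- the dienoic acid and the free resorcinol.

The real difficulty is a configurationally secure C7 carrying this hindered ester, combined with the need to form the electrophilic chromophore late.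

The key step uses two features. C3(–O2)–C9=C10–C11(=O)OH is a 4-oxobut-2-enoic acid, the oxidised ring-opened form of a 2-substituted furan bound through C4 to C4a. C1 is a formyl-level carbon on C8a, 1,5 to the C3 oxygen, so unmasking the furan gives a keto-aldehyde-type array that closes the pyran through O2–C1.

## Logic of the disconnections

**29 to 28 to 27.** The two aryl O–CH2Ar bonds are cut (29 from 28), and C11 is taken from acid to aldehyde (28 from 27). Free phenols and a free acid would interfere with acylation, organolithium and photooxygenation chemistry, and an aldehyde is what a furan delivers. The gain is that 27 and everything before it carry no acidic hydrogens. The demand is that the last two steps use only acid and a mild oxidant, because the pyran of 28 and 29 tolerates acid but not amines, base or reduction.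

**27 to 23.** The O2–C1 bond is cut, and the C3(=O)–C9=C10–C11(=O) unit is folded back into a furan. A furan survives carbanions, amide acetals and acid, so the sensitive chromophore and the side chain can be made together at the end. The gain is the loss of the pyran ring, the trienone and the unsaturated chain; 23 is a monocyclic dione. The demand is that the oxidant attacks only the furan, and that the C3 oxygen, not another nucleophile, closes onto C1.

**23 to 22.** The C1–OMe bond is exchanged for C1–NMe2. An enamine is needed as the carbon nucleophile that builds the ring, but an aminomethylene group is itself cleaved by singlet oxygen, so it must be replaced before the key step. The gain is that 22 is the direct product of ring construction. The demand is an exchange under acid mild enough for the aryl ethers.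

**22 to 14 and 19 (through 21).** The ring bond C4a–C8a and the acyl–alkynyl bond C5–C6 are cut. C4a is the β-carbon of a ynone, the one place where C8a can be joined with unambiguous regiochemistry. C8a already carries C1, so the two flanks of C7 never become equivalent. The gain is the carbocycle, and two fragments of similar size. The demand is single addition of the acetylide to the amide in the presence of an aryl ester and a vinylogous amide, followed by carbon (not oxygen) attack in a 6-endo-dig closure.

**14 to 13.** The C8a=C1 bond is cut. The methyl ketone of 13 is its only enolisable position. The gain is that C1 arrives as an enamine, which is both the nucleophile for ring closure and a mask for the C8 ketone. The demand is that the aryl ester and the amide survive the amide acetal.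

**13 to 8 and 11.** The acyl C–O bond of the ester is cut. The ester is made while the molecule is small, while only one hydroxyl is present, and before any alkyne exists, since a free tertiary hydroxyl next to a ynone would add to it. The gain is two simple fragments. The demand is a hindered esterification under conditions too weakly basic to cause an acyl shift in the ketol.

**8 to 7 to 6.** The ketone is taken back to the secondary alcohol (8 from 7), and the amide and free tertiary hydroxyl to the lactone acetal (7 from 6). The gain is that 6 is a direct aldol product. The demand is an oxidant that does not cleave the diol, and an aminolysis that spares the β-hydroxyl.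

**6 to 3 and 4; 3 to 1 and 2.** The C7–C8 bond is cut (aldol), then the acetal C–O bonds. The gain is that the quaternary centre comes from the chiral pool with retention, since the acetal centre of 3 relays the configuration while C7 is planar. The demand is attack of the electrophile anti to the tert-butyl group.

**11 to 10 to 9; 19 to 18 to 15 and 16.** The aryl O–CH2Ar bonds and the furan C2–CH2 bond are cut. The gain is commercial starting materials. The demand is an ortho ether that cannot cyclise onto the activated carboxyl group, and an alkylation of 2-furyllithium without an acidic alkyne hydrogen or SN2′ escape.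

## Other disconnections considered

**Alternative 1:** The cut is the ester bond at the C7 oxygen together with one C–C bond of the benzene ring (between the carbon bearing the ester carbonyl and the carbon bearing the methyl group). The orsellinate is grown on the C7 oxygen, not attached to it.

- Forward key step: dioxinone A2 is heated with the free tertiary alcohol A5, the compound that Alternative 2 sets out to make. A2 would lose acetone by retro-[4+2] to give acylketene A3. The hydroxyl of A5 would add to it to give the 3,5,7-trioxooctanoate A4. Aldol closure of C2 of that chain onto its C7 ketone, then dehydration, would aromatise to A1. TFA would then free the acid.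
- In its favour: a ketene is a small, linear, very electrophilic acyl donor, so the tertiary carbinol would be acylated under neutral thermal conditions. The arene arrives with free phenols, which removes the protection, hydrolysis and deprotection of the aryl branch.
- Against it here: the nucleophile is the complete azaphilone. It would have to survive about 100 °C and then the base or buffer normally needed for the aromatising aldol, while its C1 takes up nucleophiles. A4 has a competing exit, lactonisation to a 4-hydroxy-2-pyrone, which would expel A5 again. The plan also leaves open how A5 and its configuration are obtained.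
- Comparison: on the ester bond itself this alternative is the better of the two, because step 7 of the chosen route forces a 2,6-disubstituted aroyl chloride onto a tertiary ketol. On step economy of the aryl branch it is also better (no steps 5 and 6). In mechanism it replaces nucleophilic catalysis by a pericyclic ketene release and a polyketide-type aromatisation, which places three consecutive events on the most sensitive intermediate. Structurally the chosen plan is safer, since the ester is made on a small acyclic ketol and the electrophilic chromophore appears only near the end.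

**Alternative 2:** The cut is C7–C8.

- Forward key step: an intramolecular crossed benzoin reaction of A6. A carbene from a chiral triazolium salt would add to the aldehyde on the pyran. The resulting acyl anion equivalent would attack the C7 ketone of the 1,2-dione. Release of the carbene would give A5, with the catalyst choosing the face of the ketone.
- In its favour: the stereocentre is made catalytically and late, from an achiral precursor, in the event that closes the carbocycle. Aldehyde–ketone benzoin cyclisations to six-membered tertiary α-ketols are an established reaction class. No auxiliary is needed.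
- Against it here: the aldehyde is a vinylogous formate (C1 bears O2) and so a poor acceptor for the carbene. As a β-oxygenated enal, its carbene adduct could react through C1 as a homoenolate. The carbene and its base are nucleophiles that the pyran and the acrylate may not tolerate. The 1,2-dione offers two ketones, and attack at C6 would close a five-membered ring. A6 is a 4-ylidene-4H-pyran that may be hard to prepare and handle. The product still needs the hindered esterification, now on the complete chromophore.
- Comparison: both plans close the carbocycle on a C7 that already carries its oxygen. The alternative creates the stereocentre in that step; the chosen plan imports it from lactic acid. On economy of the stereocentre the alternative is better, since steps 1 to 3 and the auxiliary would not be needed. On certainty of absolute configuration the chosen plan is better (retention through a dioxolanone enolate against catalyst-dependent selectivity). In mechanism the alternative uses nucleophilic catalysis on a nucleophile-sensitive core, whereas the chosen plan completes its carbanion chemistry before the core exists. The step count would be equal or lower for the alternative only if A6 were short to make, which is the open point.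

**Alternative 3:** The cuts are C5–C6 and C4a–C8a, which excises the C5=C4a unit as an alkyne.

- Forward key step: Ni(cod)2 (zerovalent nickel) with a chiral phosphine would couple one of the two enantiotopic ketones of A8 with the terminal alkyne A9. β-Carbon elimination would open the four-membered ring, and C–C reductive elimination would give A7.
- In its favour: it is the most convergent plan, with two C–C bonds, the carbocycle and the C7 configuration set in one catalytic step from an achiral dione. A7 is the direct counterpart of 22 and carries the side chain as a ketal already at the ester oxidation level, so acid alone would unmask the C3 ketone and close the pyran. On this point (no photooxygenation, no aldehyde oxidation) the alternative is better than the chosen plan. The closing logic, C3 oxygen onto C1, is equal.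
- Against it here: nickel insertions into four-membered ketones are best established for internal alkynes and simple cyclobutanones. A terminal alkyne tends to oligomerise at zerovalent nickel and would have to insert with its CH toward C6. The ketones of A8 are vinylogous amide carbonyls, poor partners for oxidative coupling, and the strained 1,3-dione is prone to ring opening by nucleophiles. The catalyst would have to distinguish methyl from aroyloxy on the carbon next to the reacting carbonyl. A8 has no evident short synthesis.
- Comparison: structurally both routes pass through the same kind of aminomethylene dione. The alternative reaches it in one step from two fragments; the chosen plan takes steps 1 to 4, 7, 8 and 11. The alternative is organometallic ring expansion with catalyst control; the chosen plan is chiral-pool enolate chemistry plus a Michael closure, each step of a known type. The alternative is clearly better in step economy if the insertion works, but it concentrates several unverified demands in a single step.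

Key step: step 13

Remarks on the chemistry (assumptions and deliberate choices):
- Assumption: the phenols are carried as 4-methoxybenzyl (PMB) ethers. An ortho methoxymethyl ether can cyclise onto an activated carboxyl group and is cleaved by acidic methanol, which step 12 needs; PMB ethers survive both and also leave in TFA.
- The pyran closure is classed as 6-endo-trig with respect to C8a=C1 (both carbons end up in the ring). It is 6-exo-trig only when counted on the O-protonated form, C1=O+Me.
- The ester is made before any alkyne exists and after the secondary alcohol has been oxidised. Only the tertiary hydroxyl is then free, and no hydroxy-ynone, which would cyclise to a furanone, is ever formed.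
- The enamine is made before the ynone, so no amine-releasing reagent meets the ynone and the C8 ketone is masked during acetylide addition.
- 2-Propargylfuran is made from the silyl-capped bromide, because 2-furyllithium would deprotonate propargyl bromide itself.
- The carbinol centre of 6 and 7 is a mixture and is removed in step 4. The C8a=C1 geometry of 22 (drawn Z) and 23 (drawn E) is under thermodynamic control and without consequence.

## Steps

Step 1
Reactants: 1 (S)-lactic acid; 2 pivalaldehyde (2,2-dimethylpropanal)
Product: 3 (2S,5S)-2-tert-butyl-5-methyl-1,3-dioxolan-4-one (cis)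
Conditions: TsOH·H2O (cat.), H2SO4 (cat.), pentane, reflux, Dean–Stark; crystallisation from pentane/Et2O, −78 °C
Reagents that add atoms: none
Why: Acid-catalysed acetalisation with azeotropic removal of water; the cis acetal is the favoured, crystallisable isomer, so the new acetal centre is set relative to the lactate centre and can later relay its configuration.

Step 2
Reactants: 3 (2S,5S)-2-tert-butyl-5-methyl-1,3-dioxolan-4-one; 4 acetaldehyde
Product: 6 (2S,5R)-2-tert-butyl-5-[(1RS)-1-hydroxyethyl]-5-methyl-1,3-dioxolan-4-one, via lithium enolate 5 (not isolated)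
Conditions: LiN(i-Pr)2, THF, −78 °C; then 4, −78 °C; AcOH
Reagents that add atoms: none
Why: Aldol addition of the lithium enolate; acetaldehyde approaches anti to the tert-butyl group, so carbon replaces hydrogen with retention and the future C7 is fixed. The carbinol centre is uncontrolled and is oxidised in step 4.

Step 3
Reactants: 6 (2S,5R)-2-tert-butyl-5-[(1RS)-1-hydroxyethyl]-5-methyl-1,3-dioxolan-4-one
Product: 7 (2R,3RS)-2,3-dihydroxy-N-methoxy-N,2-dimethylbutanamide
Conditions: MeNH(OMe)·HCl, i-PrMgCl, THF, −20 → 0 °C; aq. NH4Cl
Reagents that add atoms: N,O-dimethylhydroxylamine hydrochloride, CNOC.Cl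
Why: Weinreb aminolysis of the activated lactone acetal by the magnesium amide; the opened hemiacetal loses pivalaldehyde and frees the tertiary hydroxyl. The quaternary centre has no α-hydrogen and cannot epimerise.

Step 4
Reactants: 7 (2R,3RS)-2,3-dihydroxy-N-methoxy-N,2-dimethylbutanamide
Product: 8 (2R)-2-hydroxy-N-methoxy-N,2-dimethyl-3-oxobutanamide
Conditions: IBX (2-iodoxybenzoic acid), DMSO, 23 °C
Reagents that add atoms: none
Why: IBX oxidises the secondary alcohol of a vicinal diol to the ketone without glycol cleavage and leaves the tertiary alcohol alone. The neutral medium avoids the base-induced acyl shift that would racemise the ketol.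

Step 5
Reactants: 9 orsellinic acid (2,4-dihydroxy-6-methylbenzoic acid)
Product: 10 4-methoxybenzyl 2,4-bis[(4-methoxybenzyl)oxy]-6-methylbenzoate
Conditions: PMBCl, K2CO3, Bu4NI (cat.), DMF, 60 °C
Reagents that add atoms: 4-methoxybenzyl chloride, COc1ccc(CCl)cc1
Why: Williamson alkylation of both phenoxides and of the carboxylate. A benzyl-type ortho ether cannot close onto an activated carboxyl group and is stable to base and mild acid.

Step 6
Reactants: 10 4-methoxybenzyl 2,4-bis[(4-methoxybenzyl)oxy]-6-methylbenzoate
Product: 11 2,4-bis[(4-methoxybenzyl)oxy]-6-methylbenzoic acid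
Conditions: KOH, DMSO/H2O, 80 °C; then aq. KHSO4, 0 °C
Reagents that add atoms: potassium hydroxide, [K+].[OH-]
Why: Hydroxide cleavage of the hindered benzylic ester in a dipolar solvent; the aryl ethers are inert to base, and cold, brief acidification spares them.

Step 7
Reactants: 8 (2R)-2-hydroxy-N-methoxy-N,2-dimethyl-3-oxobutanamide; 11 2,4-bis[(4-methoxybenzyl)oxy]-6-methylbenzoic acid
Product: 13 (2R)-1-[methoxy(methyl)amino]-2-methyl-1,3-dioxobutan-2-yl 2,4-bis[(4-methoxybenzyl)oxy]-6-methylbenzoate, via aroyl chloride 12 (not isolated)
Conditions: 11, Me2C=C(Cl)NMe2, CH2Cl2, 0 → 23 °C; then 8, Et3N, DMAP, CH2Cl2, 0 → 40 °C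
Reagents that add atoms: none
Why: Neutral conversion of the acid into its chloride by the α-chloroenamine, then DMAP-catalysed acylation of the only hydroxyl. This is the reaction type used to acylate the tertiary 7-hydroxyl of azaphilones with 2,6-disubstituted aroyl chlorides. No bond to the stereocentre is broken.

Step 8
Reactants: 13 (2R)-1-[methoxy(methyl)amino]-2-methyl-1,3-dioxobutan-2-yl 2,4-bis[(4-methoxybenzyl)oxy]-6-methylbenzoate
Product: 14 (2R,4E)-5-(dimethylamino)-1-[methoxy(methyl)amino]-2-methyl-1,3-dioxopent-4-en-2-yl 2,4-bis[(4-methoxybenzyl)oxy]-6-methylbenzoate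
Conditions: Me2NCH(OMe)2, toluene, 90 °C
Reagents that add atoms: N,N-dimethylformamide dimethyl acetal, COC(OC)N(C)C
Why: Aminomethylenation of the only enolisable position gives the (E)-enaminone. This brings in C1, turns the future C8a into a carbon nucleophile and masks the C8 ketone as a vinylogous amide. The 2,6-disubstituted aryl ester resists intramolecular attack by the enolate.

Step 9
Reactants: 15 furan; 16 3-bromo-1-(trimethylsilyl)prop-1-yne
Product: 18 [3-(furan-2-yl)prop-1-yn-1-yl]trimethylsilane, via 2-furyllithium 17 (not isolated)
Conditions: n-BuLi, THF, −78 → 0 °C; then 16, −78 → 23 °C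
Reagents that add atoms: none
Why: α-Lithiation of furan and SN2 alkylation; the silyl cap removes the acidic alkyne hydrogen and hinders SN2′ attack to an allene.

Step 10
Reactants: 18 [3-(furan-2-yl)prop-1-yn-1-yl]trimethylsilane
Product: 19 2-(prop-2-yn-1-yl)furan
Conditions: K2CO3 (cat.), MeOH, 0 °C
Reagents that add atoms: none
Why: Methanolysis of the alkynyl–silicon bond with catalytic carbonate; low temperature and short contact limit propargyl-to-allenyl isomerisation of the doubly activated CH2.

Step 11
Reactants: 14 (2R,4E)-5-(dimethylamino)-1-[methoxy(methyl)amino]-2-methyl-1,3-dioxopent-4-en-2-yl 2,4-bis[(4-methoxybenzyl)oxy]-6-methylbenzoate; 19 2-(prop-2-yn-1-yl)furan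
Product: 22 (1S)-3-[(Z)-(dimethylamino)methylidene]-4-(furan-2-ylmethyl)-1-methyl-2,6-dioxocyclohex-4-en-1-yl 2,4-bis[(4-methoxybenzyl)oxy]-6-methylbenzoate, via lithium acetylide 20 (not isolated), via ynone enaminone 21 (not isolated)
Conditions: 19, n-BuLi, THF, −78 °C; then 14, −78 → −20 °C; AcOH, pH 4 buffer wash; EtOH, 50 °C
Reagents that add atoms: none
Why: The acetylide adds once to the Weinreb amide, whose chelate releases the ynone only on quench; the vinylogous amide and the hindered aryl ester are less electrophilic. On warming, the enaminone α-carbon (C8a) adds to the ynone β-carbon (C4a) in a 6-endo-dig Michael addition, the reaction type that opens the Bohlmann–Rahtz sequence, and proton transfer gives the conjugated dione. C7 is untouched and its flanks stay different; the descriptor changes from R to S only through the priority rules.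

Step 12
Reactants: 22 (1S)-3-[(Z)-(dimethylamino)methylidene]-4-(furan-2-ylmethyl)-1-methyl-2,6-dioxocyclohex-4-en-1-yl 2,4-bis[(4-methoxybenzyl)oxy]-6-methylbenzoate
Product: 23 (1S)-4-(furan-2-ylmethyl)-3-[(E)-methoxymethylidene]-1-methyl-2,6-dioxocyclohex-4-en-1-yl 2,4-bis[(4-methoxybenzyl)oxy]-6-methylbenzoate
Conditions: CSA (camphor-10-sulfonic acid, 1.1 equiv), MeOH, 3 Å MS, 0 → 23 °C; NaHCO3
Reagents that add atoms: methanol, CO
Why: Acid-mediated addition–elimination at C1: the O-protonated vinylogous amide takes up methanol and releases dimethylamine, which the stoichiometric acid holds as its ammonium salt. The resulting vinylogous ester is far less reactive toward singlet oxygen than the enamine and carries a leaving group for the pyran closure.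

Step 13
Reactants: 23 (1S)-4-(furan-2-ylmethyl)-3-[(E)-methoxymethylidene]-1-methyl-2,6-dioxocyclohex-4-en-1-yl 2,4-bis[(4-methoxybenzyl)oxy]-6-methylbenzoate
Product: 27 (7S)-7-methyl-6,8-dioxo-3-[(1E)-3-oxoprop-1-en-1-yl]-7,8-dihydro-6H-isochromen-7-yl 2,4-bis[(4-methoxybenzyl)oxy]-6-methylbenzoate, via furan endoperoxide 24 (not isolated), via cis-oxoenal 25 (not isolated), via trans-oxoenal 26 (not isolated)
Conditions: O2, 5,10,15,20-tetraphenylporphyrin (cat.), visible light, CH2Cl2, −78 °C; Me2S, −78 → 23 °C; then CSA (cat.), 23 °C, dark
Reagents that add atoms: oxygen, O=O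
Why: Sensitised singlet oxygen adds [4+2] across the two α-carbons of the furan (the future C3 and C11) to give the bicyclic endoperoxide 24, and Me2S cleaves its O–O bond to unveil the C3 ketone and the C11 aldehyde of the cis-oxoenal 25. Acid then equilibrates 25 to the trans isomer 26 and promotes enolisation of the C3 ketone toward C4, whose hydrogens are activated by C3=O and, through C4a=C5, by the C6 carbonyl. The enol oxygen adds to C1 of the O-protonated vinylogous ester and methanol is expelled, which forms O2–C1 and the pyran ring. The closure is 6-endo-trig with respect to C8a=C1, or equivalently a 6-exo-trig addition to the oxocarbenium C1=O+Me of the protonated form. The closest known reaction types are the dye-sensitised photooxygenation of 2-alkylfurans with sulfide reduction to 4-oxo-2-enals, and the acid cyclodehydration of keto-aldehydes to pyrans that also closes this ring in biosynthesis. No stereocentre is formed; C7 is quaternary, has no acidic hydrogen and keeps two different flanks, so its configuration is not at risk. The step needs oxidation of the furan only, which the substrate secures because the electron-rich furan diene reacts with singlet oxygen far faster than the acceptor-substituted enol ether, the enone or the anisole-type rings. The E geometry of C9=C10 is the thermodynamic outcome of acid equilibration, and only the C3 oxygen can reach C1 in a six-membered array.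

Step 14
Reactants: 27 (7S)-7-methyl-6,8-dioxo-3-[(1E)-3-oxoprop-1-en-1-yl]-7,8-dihydro-6H-isochromen-7-yl 2,4-bis[(4-methoxybenzyl)oxy]-6-methylbenzoate
Product: 28 (2E)-3-[(7S)-7-({2,4-bis[(4-methoxybenzyl)oxy]-6-methylbenzoyl}oxy)-7-methyl-6,8-dioxo-7,8-dihydro-6H-isochromen-3-yl]prop-2-enoic acid
Conditions: NaClO2, NaH2PO4, 2-methyl-2-butene, t-BuOH/THF/H2O, 0 → 23 °C
Reagents that add atoms: sodium chlorite, [Na+].[O-]Cl=O
Why: Pinnick oxidation takes the enal to the enoic acid in a weakly acidic buffer without touching the alkenes; 2-methyl-2-butene traps the hypochlorous acid that could chlorinate the electron-rich rings or the pyran.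

Step 15
Reactants: 28 (2E)-3-[(7S)-7-({2,4-bis[(4-methoxybenzyl)oxy]-6-methylbenzoyl}oxy)-7-methyl-6,8-dioxo-7,8-dihydro-6H-isochromen-3-yl]prop-2-enoic acid
Product: 29 (S)-mitorubrinic acid, (2E)-3-[(7S)-7-[(2,4-dihydroxy-6-methylbenzoyl)oxy]-7-methyl-6,8-dioxo-7,8-dihydro-6H-isochromen-3-yl]prop-2-enoic acid
Conditions: TFA, anisole, CH2Cl2, 0 °C
Reagents that add atoms: none
Why: Acidolysis of the two aryl 4-methoxybenzyl ethers; the benzyl cation is trapped by anisole in a Friedel–Crafts alkylation. The azaphilone core, the tertiary ester (which cannot ionise next to two carbonyl groups) and the dienoic acid are stable to TFA.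

## Compound list

1 | (S)-lactic acid | C[C@H](O)C(=O)O | starting material
2 | pivalaldehyde | CC(C)(C)C=O | starting material
3 | (2S,5S)-2-tert-butyl-5-methyl-1,3-dioxolan-4-one | C[C@@H]1O[C@H](C(C)(C)C)OC1=O | intermediate
4 | acetaldehyde | CC=O | starting material
5 | lithium (2S)-2-tert-butyl-5-methyl-1,3-dioxol-4-olate (lithium enolate of 3) | CC1=C([O-])O[C@@H](C(C)(C)C)O1.[Li+] | intermediate
6 | (2S,5R)-2-tert-butyl-5-[(1RS)-1-hydroxyethyl]-5-methyl-1,3-dioxolan-4-one | C[C@]1(C(C)O)O[C@H](C(C)(C)C)OC1=O | intermediate
7 | (2R,3RS)-2,3-dihydroxy-N-methoxy-N,2-dimethylbutanamide | C[C@](C(=O)N(C)OC)(C(C)O)O | intermediate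
8 | (2R)-2-hydroxy-N-methoxy-N,2-dimethyl-3-oxobutanamide | C[C@](C(=O)N(C)OC)(C(C)=O)O | intermediate
9 | orsellinic acid | Cc1cc(O)cc(O)c1C(=O)O | starting material
10 | 4-methoxybenzyl 2,4-bis[(4-methoxybenzyl)oxy]-6-methylbenzoate | Cc1cc(OCc2ccc(OC)cc2)cc(OCc2ccc(OC)cc2)c1C(=O)OCc1ccc(OC)cc1 | intermediate
11 | 2,4-bis[(4-methoxybenzyl)oxy]-6-methylbenzoic acid | Cc1cc(OCc2ccc(OC)cc2)cc(OCc2ccc(OC)cc2)c1C(=O)O | intermediate
12 | 2,4-bis[(4-methoxybenzyl)oxy]-6-methylbenzoyl chloride | Cc1cc(OCc2ccc(OC)cc2)cc(OCc2ccc(OC)cc2)c1C(=O)Cl | intermediate
13 | (2R)-1-[methoxy(methyl)amino]-2-methyl-1,3-dioxobutan-2-yl 2,4-bis[(4-methoxybenzyl)oxy]-6-methylbenzoate | Cc1cc(OCc2ccc(OC)cc2)cc(OCc2ccc(OC)cc2)c1C(=O)O[C@](C)(C(C)=O)C(=O)N(C)OC | intermediate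
14 | (2R,4E)-5-(dimethylamino)-1-[methoxy(methyl)amino]-2-methyl-1,3-dioxopent-4-en-2-yl 2,4-bis[(4-methoxybenzyl)oxy]-6-methylbenzoate | Cc1cc(OCc2ccc(OC)cc2)cc(OCc2ccc(OC)cc2)c1C(=O)O[C@](C)(C(=O)/C=C/N(C)C)C(=O)N(C)OC | intermediate
15 | furan | c1ccoc1 | starting material
16 | 3-bromo-1-(trimethylsilyl)prop-1-yne | C[Si](C)(C)C#CCBr | starting material
17 | 2-furyllithium | [Li]c1ccco1 | intermediate
18 | [3-(furan-2-yl)prop-1-yn-1-yl]trimethylsilane | C[Si](C)(C)C#CCc1ccco1 | intermediate
19 | 2-(prop-2-yn-1-yl)furan | C#CCc1ccco1 | intermediate
20 | [3-(furan-2-yl)prop-1-yn-1-yl]lithium | [Li]C#CCc1ccco1 | intermediate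
21 | (1E,4R)-1-(dimethylamino)-8-(furan-2-yl)-4-methyl-3,5-dioxooct-1-en-6-yn-4-yl 2,4-bis[(4-methoxybenzyl)oxy]-6-methylbenzoate | Cc1cc(OCc2ccc(OC)cc2)cc(OCc2ccc(OC)cc2)c1C(=O)O[C@](C)(C(=O)/C=C/N(C)C)C(=O)C#CCc1ccco1 | intermediate
22 | (1S)-3-[(Z)-(dimethylamino)methylidene]-4-(furan-2-ylmethyl)-1-methyl-2,6-dioxocyclohex-4-en-1-yl 2,4-bis[(4-methoxybenzyl)oxy]-6-methylbenzoate | Cc1cc(OCc2ccc(OC)cc2)cc(OCc2ccc(OC)cc2)c1C(=O)O[C@@]1(C)C(=O)C=C(Cc2ccco2)/C(=C/N(C)C)C1=O | intermediate
23 | (1S)-4-(furan-2-ylmethyl)-3-[(E)-methoxymethylidene]-1-methyl-2,6-dioxocyclohex-4-en-1-yl 2,4-bis[(4-methoxybenzyl)oxy]-6-methylbenzoate | Cc1cc(OCc2ccc(OC)cc2)cc(OCc2ccc(OC)cc2)c1C(=O)O[C@@]1(C)C(=O)C=C(Cc2ccco2)/C(=C\OC)C1=O | intermediate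
24 | (1S)-3-[(E)-methoxymethylidene]-1-methyl-2,6-dioxo-4-[(2,3,7-trioxabicyclo[2.2.1]hept-5-en-1-yl)methyl]cyclohex-4-en-1-yl 2,4-bis[(4-methoxybenzyl)oxy]-6-methylbenzoate (bridgehead centres unassigned) | Cc1cc(OCc2ccc(OC)cc2)cc(OCc2ccc(OC)cc2)c1C(=O)O[C@@]1(C)C(=O)C=C(CC23C=CC(OO2)O3)/C(=C\OC)C1=O | intermediate
25 | (1S)-4-[(3Z)-2,5-dioxopent-3-en-1-yl]-3-[(E)-methoxymethylidene]-1-methyl-2,6-dioxocyclohex-4-en-1-yl 2,4-bis[(4-methoxybenzyl)oxy]-6-methylbenzoate | Cc1cc(OCc2ccc(OC)cc2)cc(OCc2ccc(OC)cc2)c1C(=O)O[C@@]1(C)C(=O)C=C(CC(=O)/C=C\C=O)/C(=C\OC)C1=O | intermediate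
26 | (1S)-4-[(3E)-2,5-dioxopent-3-en-1-yl]-3-[(E)-methoxymethylidene]-1-methyl-2,6-dioxocyclohex-4-en-1-yl 2,4-bis[(4-methoxybenzyl)oxy]-6-methylbenzoate | Cc1cc(OCc2ccc(OC)cc2)cc(OCc2ccc(OC)cc2)c1C(=O)O[C@@]1(C)C(=O)C=C(CC(=O)/C=C/C=O)/C(=C\OC)C1=O | intermediate
27 | (7S)-7-methyl-6,8-dioxo-3-[(1E)-3-oxoprop-1-en-1-yl]-7,8-dihydro-6H-isochromen-7-yl 2,4-bis[(4-methoxybenzyl)oxy]-6-methylbenzoate | Cc1cc(OCc2ccc(OC)cc2)cc(OCc2ccc(OC)cc2)c1C(=O)O[C@@]1(C)C(=O)C=C2C=C(/C=C/C=O)OC=C2C1=O | intermediate
28 | (2E)-3-[(7S)-7-({2,4-bis[(4-methoxybenzyl)oxy]-6-methylbenzoyl}oxy)-7-methyl-6,8-dioxo-7,8-dihydro-6H-isochromen-3-yl]prop-2-enoic acid | Cc1cc(OCc2ccc(OC)cc2)cc(OCc2ccc(OC)cc2)c1C(=O)O[C@@]1(C)C(=O)C=C2C=C(/C=C/C(=O)O)OC=C2C1=O | intermediate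
29 | (S)-mitorubrinic acid | Cc1cc(O)cc(O)c1C(=O)O[C@@]1(C)C(=O)C=C2C=C(/C=C/C(=O)O)OC=C2C1=O | target

## Step count and least certain steps

Total: 15 steps. Longest linear sequence: 11 steps (steps 1, 2, 3, 4, 7, 8, 11, 12, 13, 14, 15, from 1 to 29). The aryl branch (steps 5, 6) and the alkyne branch (steps 9, 10) have two steps each.

**Step 13 (key step).** The photooxygenation may not stay on the furan. The substrate is itself a light-absorbing push–pull dienone that can bleach or act as a sensitiser, and its enol ether can react slowly. The cis-oxoenal can also react at its aldehyde (aldol attack of the doubly activated C4 on C11) before it isomerises and closes. Fallback: from 23, open the furan without light by electrophilic bromination–hydrolysis (NBS, NaHCO3, acetone/H2O, −20 °C, then pyridine, which isomerises the first-formed cis product). This gives 26 as an isolated compound. Separate cyclisation with catalytic CSA in CH2Cl2 then returns to the route at 27. No new compound is involved.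

**Step 7.** Acylation of a tertiary, electron-poor hydroxyl by a 2,6-disubstituted aroyl donor may be slow. The base then has time to promote a degenerate acyl shift in the α-ketol, which would erode the enantiopurity, or simply to give no conversion. Fallback: from 7, silylate the secondary hydroxyl selectively (t-BuMe2SiCl, imidazole, DMF) to the silyl ether of the diol amide F1. Deprotonate the tertiary hydroxyl (LiN(SiMe3)2, THF, −78 °C) and acylate the alkoxide with 12 to the silylated ester F2; no ketol is present, so no acyl shift is possible. Remove the silyl group (HF·pyridine, THF) to the hydroxy ester F3, and oxidise with IBX to rejoin the route at 13.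

**Step 12.** The exchange may stop short, because the vinylogous amide is the more stabilised partner. Adventitious water may divert material to the free hydroxymethylene compound, or a benzyl ether may be partly lost. Fallback: from 22, hydrolyse deliberately (1 M HCl, THF, 0 °C) to the hydroxymethylene dione F4. Convert its aldehyde-level enol into the methyl enol ether under thermodynamic control (HC(OMe)3, CSA cat., MeOH) to rejoin the route at 23.

**Step 11.** Several things may go wrong after the acetylide addition: conjugate addition of the liberated N,O-dimethylhydroxylamine or of ethanol to the ynone; propargyl-to-allenyl isomerisation; or a neutral enaminone that attacks too slowly or through oxygen. Fallback: isolate 21 after the buffered work-up and hydrolyse its enamine (aqueous oxalic acid, THF) to the hydroxymethylene ynone F5. Close the ring as a base-catalysed 6-endo-dig Michael addition of the 1,3-dicarbonyl anion (Cs2CO3 cat., MeCN, 0 °C), which gives F4. Methylate F4 as in the fallback of step 12 to rejoin the route at 23.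

**Step 15.** The 4-methoxybenzyl cation may re-alkylate the liberated electron-rich resorcinol ring, and the chelated ortho ether may come off incompletely. Fallback: from 28, remove both ethers oxidatively (DDQ, CH2Cl2/pH 7 buffer). The benzyl groups leave as 4-methoxybenzaldehyde, no free benzyl cation is formed, and 29 is reached directly. No new compound is involved.

## Further compounds

F0 | step 13 | none | none
F1 | step 7 | (2R,3RS)-3-{[tert-butyl(dimethyl)silyl]oxy}-2-hydroxy-N-methoxy-N,2-dimethylbutanamide | C[C@](C(=O)N(C)OC)(C(C)O[Si](C)(C)C(C)(C)C)O
F2 | step 7 | (2R,3RS)-3-{[tert-butyl(dimethyl)silyl]oxy}-1-[methoxy(methyl)amino]-2-methyl-1-oxobutan-2-yl 2,4-bis[(4-methoxybenzyl)oxy]-6-methylbenzoate | Cc1cc(OCc2ccc(OC)cc2)cc(OCc2ccc(OC)cc2)c1C(=O)O[C@](C)(C(C)O[Si](C)(C)C(C)(C)C)C(=O)N(C)OC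
F3 | step 7 | (2R,3RS)-3-hydroxy-1-[methoxy(methyl)amino]-2-methyl-1-oxobutan-2-yl 2,4-bis[(4-methoxybenzyl)oxy]-6-methylbenzoate | Cc1cc(OCc2ccc(OC)cc2)cc(OCc2ccc(OC)cc2)c1C(=O)O[C@](C)(C(C)O)C(=O)N(C)OC
F4 | step 12 | (1S)-4-(furan-2-ylmethyl)-3-[(Z)-hydroxymethylidene]-1-methyl-2,6-dioxocyclohex-4-en-1-yl 2,4-bis[(4-methoxybenzyl)oxy]-6-methylbenzoate | Cc1cc(OCc2ccc(OC)cc2)cc(OCc2ccc(OC)cc2)c1C(=O)O[C@@]1(C)C(=O)C=C(Cc2ccco2)/C(=C/O)C1=O
F5 | step 11 | (1Z,4R)-8-(furan-2-yl)-1-hydroxy-4-methyl-3,5-dioxooct-1-en-6-yn-4-yl 2,4-bis[(4-methoxybenzyl)oxy]-6-methylbenzoate | Cc1cc(OCc2ccc(OC)cc2)cc(OCc2ccc(OC)cc2)c1C(=O)O[C@](C)(C(=O)/C=C\O)C(=O)C#CCc1ccco1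
F0 | step 15 | none | none
A1 | alternative 1 | mitorubrinic acid tert-butyl ester | Cc1cc(O)cc(O)c1C(=O)O[C@@]1(C)C(=O)C=C2C=C(/C=C/C(=O)OC(C)(C)C)OC=C2C1=O
A2 | alternative 1 | 2,2-dimethyl-6-(2,4-dioxopentyl)-4H-1,3-dioxin-4-one | CC(=O)CC(=O)CC1=CC(=O)OC(C)(C)O1
A3 | alternative 1 | 3,5,7-trioxooct-1-en-1-one (acylketene) | CC(=O)CC(=O)CC(=O)C=C=O
A4 | alternative 1 | (7S)-3-[(1E)-3-tert-butoxy-3-oxoprop-1-en-1-yl]-7-methyl-6,8-dioxo-7,8-dihydro-6H-isochromen-7-yl 3,5,7-trioxooctanoate | CC(=O)CC(=O)CC(=O)CC(=O)O[C@@]1(C)C(=O)C=C2C=C(/C=C/C(=O)OC(C)(C)C)OC=C2C1=O
A5 | alternative 2 | tert-butyl (2E)-3-[(7S)-7-hydroxy-7-methyl-6,8-dioxo-7,8-dihydro-6H-isochromen-3-yl]prop-2-enoate | O[C@@]1(C)C(=O)C=C2C=C(/C=C/C(=O)OC(C)(C)C)OC=C2C1=O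
A6 | alternative 2 | tert-butyl (2E)-3-[4-(2,3-dioxobutylidene)-5-formyl-4H-pyran-2-yl]prop-2-enoate | CC(=O)C(=O)/C=C1/C=C(/C=C/C(=O)OC(C)(C)C)OC=C1C=O
A7 | alternative 3 | (1S)-4-({2-[(1E)-3-tert-butoxy-3-oxoprop-1-en-1-yl]-1,3-dioxolan-2-yl}methyl)-3-[(Z)-(dimethylamino)methylidene]-1-methyl-2,6-dioxocyclohex-4-en-1-yl 2,4-bis(methoxymethoxy)-6-methylbenzoate | Cc1cc(OCOC)cc(OCOC)c1C(=O)O[C@@]1(C)C(=O)C=C(CC2(/C=C/C(=O)OC(C)(C)C)OCCO2)/C(=C/N(C)C)C1=O
A8 | alternative 3 | 3-[(dimethylamino)methylidene]-1-methyl-2,4-dioxocyclobutyl 2,4-bis(methoxymethoxy)-6-methylbenzoate | Cc1cc(OCOC)cc(OCOC)c1C(=O)OC1(C)C(=O)C(=CN(C)C)C1=O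
A9 | alternative 3 | tert-butyl (2E)-3-[2-(prop-2-yn-1-yl)-1,3-dioxolan-2-yl]prop-2-enoate | C#CCC1(/C=C/C(=O)OC(C)(C)C)OCCO1
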